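(The numbers are made up.)

Set the constants side by side: coupling at 0.45 /M/s stands far above the side steps at 0.017 /M/s and 0.019 /M/s, while second end groups also decay at 0.026 /s.

    first end groups + second end groups → links + by-product (k1 = 0.45 /M/s)
    first end groups + links → side product (k2 = 0.017 /M/s)
    2 first end groups → homo dimer (k3 = 0.019 /M/s)
    second end groups → decomposed reagent (k4 = 0.026 /s)

| flask | first end groups | second end groups | time |
|---|---|---|---|
| south-east | 0.40 M | 0.410 M | 15 s |
| east | 0.40 M | 0.610 M | 15 s |

1. which of these there is most of at the end, counted by the first end groups in it, south-east (side product / first end groups / links)
2. which of these there is most of at the end, counted by the first end groups in it, east (side product / first end groups / links)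
3. final amount of the leader among these, as a percentage of the first end groups charged, in south-east
4. final amount of the leader among these, as a percentage of the first end groups charged, in east

- percent here means first end groups units held: one side product or homo dimer counts as two
- for a step with 2 of a species take k times the square, and two of it per event
- run time (south-east): 15 s

1. Turn the question round: first end groups lead if the run stops before links catch up with them.

2. Leave out every step but coupling, and solve for the moment links equal the first end groups left. That time is the logarithm of 2 minus the charge of first end groups over that of second end groups, divided by the coupling constant times the difference of the charges.

3. South-east gives 5.36 s, the crossing time, the time at which links overtake [first end groups]. East gives 3.13 s.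

4. Compare: the run of 15 s is 2.80 times the south-east crossing time and longer than the east one. Decay has a half-life of 26.7 s, longer than either crossing time.

5. For the amounts, decay thins [second end groups], so count the run as 12.4 s at full strength. By the same solution I reckon 29.8% of the first end groups left in south-east and 13.4% in east. So I name links as the leader in south-east and links in east.

6. Take off the homo dimer. At the starting charges, coupling's share of first end groups (its selectivity) is 92.4% in south-east and 94.8% in east. I commit to 64.9% links in south-east and 82.1% in east.

The forecast named links in south-east and links in east, at 62% and 78%, both a little below my figures: “The extra second end groups in east speed the coupling and offset that decay”.

South-east ends with links at 63.9% over 26.4% first end groups, and east with links at 80.8% over 12.1%. In south-east at 7.50 s, past its crossing time of 5.36 s, links stand at 52.9% over 40.6% first end groups. The east flask read at 4.0 s, past its crossing time of 3.13 s, holds 53.9% links over 42.4% first end groups.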